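**Retrosynthetic overview**

1. The strategy rests on C2 of the pyran ring. It is a fully substituted allylic aryl-ether carbon bearing O1, the C3=C4 alkene, a methyl group and the CH2CH2 tether, and it lies too far from the cyclohexane stereocentres for substrate control. It is disconnected at O1–C2 (Pd-catalysed asymmetric allylic etherification of a 2-vinylphenol with an E allylic carbonate) and at C3=C4 (ring-closing metathesis).
2. The C5/C6 catechol is traced back to the 5,6-quinone and then to a C6 phenol (ortho-oxygenation). The arene therefore comes from 5-bromovanillin by vinylation, Dakin oxidation and monosilylation.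
3. The E carbonate comes from a terminal alkyne (methylalumination, formaldehyde), the exocyclic methylene from a ketone, and the alkynyl ketone from Eschenmoser–Tanabe fragmentation of an epoxy octalone.
4. The octalone comes from 2,6-dimethylcyclohexanone by Michael addition of its (S)-1-phenylethylamine imine to methyl vinyl ketone and aldol condensation; these two operations set the quaternary and the secondary methyl centres.
5. Ring order: the carbocycle is bought; a second carbocycle is annulated (step 3), bridged by an oxirane (step 4) and cleaved again (step 5); the pyran ring is closed last (step 13).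

Key step: step 12

Remark on the chemistry: the absolute sense of step 12 is assigned from the face-selection model for this ligand family. The (S,S)-diamide ligand is assumed to pair with the E carbonate to give 2S; if a model correlation shows the opposite sense, the antipodal ligand is used with no other change.

**Route**

Step 1
Reactants: 1 2,6-dimethylcyclohexanone (commercial cis/trans mixture); 2 (S)-1-phenylethylamine
Product: 3 (S)-N-(2,6-dimethylcyclohexylidene)-1-phenylethanamine
Conditions: p-TsOH (cat.), toluene, reflux, Dean–Stark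
Reagents that add atoms: none
Why: Acid-catalysed imine condensation driven by azeotropic removal of water; the amine stereocentre is untouched and the ring α-centres need no control because they pass through the enamine in step 2.

Step 2
Reactants: 3 (S)-N-(2,6-dimethylcyclohexylidene)-1-phenylethanamine; 4 methyl vinyl ketone
Product: 6 (2R)-2,6-dimethyl-2-(3-oxobutyl)cyclohexan-1-one (C6 epimers), via Michael adduct imine 5 (not isolated)
Conditions: 4 (1.3 equiv), THF, 40 °C; then AcOH/H2O, rt
Reagents that add atoms: water (O)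
Why: Michael addition of a chiral imine through its secondary enamine tautomer, with ene-like internal N–H transfer in a compact cyclic transition state; the enone should approach the enamine face away from the phenyl group, which for the (S)-amine gives the R quaternary carbon as established for 2-methylcyclohexanone imines, and aqueous acid then hydrolyses the adduct and returns the amine.

Step 3
Reactants: 6 (2R)-2,6-dimethyl-2-(3-oxobutyl)cyclohexan-1-one
Product: 8 (4aR,8R)-4a,8-dimethyl-4,4a,5,6,7,8-hexahydronaphthalen-2(3H)-one, via ketol 7 (not isolated)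
Conditions: NaOMe (0.3 equiv), MeOH, 60 °C, prolonged
Reagents that add atoms: none
Why: Intramolecular aldol condensation (second half of a Robinson annulation) closes the cyclohexenone; prolonged base exposure should equilibrate C8 through the dienolate to the equatorial methyl trans to the angular methyl, the cis isomer being disfavoured by a 1,3-diaxial methyl/methyl contact.

Step 4
Reactants: 8 (4aR,8R)-4a,8-dimethyl-4,4a,5,6,7,8-hexahydronaphthalen-2(3H)-one
Product: 9 (4aR,8R)-1,8a-epoxy-4a,8-dimethyloctahydronaphthalen-2(1H)-one (both oxirane epimers)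
Conditions: H2O2 (30 %), NaOH (0.3 equiv), MeOH, 0 °C to rt
Reagents that add atoms: hydrogen peroxide (OO)
Why: Weitz–Scheffer nucleophilic epoxidation by conjugate addition of hydroperoxide to the enone; the oxirane configuration is irrelevant because both epimers fragment to the same product, and C8 is no longer acidic once the enone is consumed.

Step 5
Reactants: 9 (4aR,8R)-1,8a-epoxy-4a,8-dimethyloctahydronaphthalen-2(1H)-one
Product: 11 (2R,6R)-2-(but-3-yn-1-yl)-2,6-dimethylcyclohexan-1-one, via epoxy tosylhydrazone 10 (not isolated)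
Conditions: TsNHNH2 (1.1 equiv), AcOH/CH2Cl2 1:1, −20 °C to rt
Reagents that add atoms: none
Why: Eschenmoser–Tanabe fragmentation: the hydrazone opens the oxirane to an azoalkene alkoxide, which fragments with loss of dinitrogen and sulfinate to the ketone and the terminal alkyne; no bond to either stereocentre is broken, and the cold, weakly acidic medium should leave the new α-centre unepimerised.

Step 6
Reactants: 11 (2R,6R)-2-(but-3-yn-1-yl)-2,6-dimethylcyclohexan-1-one
Product: 12 (1R,3R)-1-(but-3-yn-1-yl)-1,3-dimethyl-2-methylidenecyclohexane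
Conditions: Zn, CH2Br2, TiCl4, THF, −40 to 5 °C (pre-aged reagent); then 11, CH2Cl2, rt
Reagents that add atoms: dibromomethane (BrCBr)
Why: Lombardo methylenation with a non-basic geminal dimetallic methylene reagent, used because this ketone has no thermodynamic bias at C6 and an ylide would epimerise it; the terminal alkyne is tolerated.

Step 7
Reactants: 12 (1R,3R)-1-(but-3-yn-1-yl)-1,3-dimethyl-2-methylidenecyclohexane
Product: 15 (2E)-5-[(1R,3R)-1,3-dimethyl-2-methylidenecyclohexyl]-3-methylpent-2-en-1-ol, via alkenylalane 13 (not isolated), via lithium alanate 14 (not isolated)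
Conditions: Me3Al (3 equiv), Cp2ZrCl2 (0.3 equiv), CH2Cl2, 0 °C to rt; evaporate; n-BuLi, THF/hexane, −78 °C; (CH2O)n, rt; aq. HCl
Reagents that add atoms: trimethylaluminium (C[Al](C)C); paraformaldehyde (C=O as the formaldehyde unit)
Why: Negishi zirconium-catalysed carboalumination adds methyl and aluminium syn across the terminal alkyne with aluminium on the terminal carbon, and hydroxymethylation of the derived alanate proceeds with retention, so a single E trisubstituted alkene is expected; the hindered exocyclic alkene does not react.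

Step 8
Reactants: 15 (2E)-5-[(1R,3R)-1,3-dimethyl-2-methylidenecyclohexyl]-3-methylpent-2-en-1-ol
Product: 16 (2E)-5-[(1R,3R)-1,3-dimethyl-2-methylidenecyclohexyl]-3-methylpent-2-en-1-yl methyl carbonate
Conditions: ClCO2Me, pyridine, CH2Cl2, 0 °C
Reagents that add atoms: methyl chloroformate (COC(=O)Cl)
Why: Acylation of a primary allylic alcohol by a chloroformate under mild base, which does not touch the alkene geometry.

Step 9
Reactants: 17 5-bromovanillin
Product: 18 4-hydroxy-3-methoxy-5-vinylbenzaldehyde
Conditions: potassium vinyltrifluoroborate (1.2 equiv), PdCl2(dppf)·CH2Cl2 (3 mol %), Cs2CO3 (3 equiv), THF/H2O 9:1, 80 °C; acidic work-up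
Reagents that add atoms: potassium vinyltrifluoroborate ([K+].F[B-](F)(F)C=C)
Why: Suzuki–Miyaura coupling of an aryl bromide with a vinyltrifluoroborate, which tolerates the free phenol and the aldehyde.

Step 10
Reactants: 18 4-hydroxy-3-methoxy-5-vinylbenzaldehyde
Product: 20 2-methoxy-6-vinylbenzene-1,4-diol, via aryl formate 19 (not isolated)
Conditions: H2O2 (30 %, 1.3 equiv), NaOH (1.1 equiv), THF/H2O, 0 °C to rt, N2, degassed; then aq. HCl
Reagents that add atoms: hydrogen peroxide (OO)
Why: Dakin oxidation of a para-hydroxybenzaldehyde: hydroperoxide adds to the aldehyde, the electron-rich aryl group migrates to oxygen and the formate is saponified in situ; the styrene is not electrophilic enough for alkaline peroxide.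

Step 11
Reactants: 20 2-methoxy-6-vinylbenzene-1,4-diol
Product: 21 4-(tert-butyldimethylsilyloxy)-2-methoxy-6-vinylphenol
Conditions: TBSCl (1.0 equiv), imidazole (2 equiv), CH2Cl2/DMF, −20 to 0 °C
Reagents that add atoms: tert-butyldimethylsilyl chloride (CC(C)(C)[Si](C)(C)Cl)
Why: Silylation should favour the C4 hydroxyl, which has two ortho hydrogens, over the C1 hydroxyl, which is flanked by methoxy and vinyl groups and hydrogen-bonded to the methoxy oxygen.

Step 12
Reactants: 16 (2E)-5-[(1R,3R)-1,3-dimethyl-2-methylidenecyclohexyl]-3-methylpent-2-en-1-yl methyl carbonate; 21 4-(tert-butyldimethylsilyloxy)-2-methoxy-6-vinylphenol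
Product: 22 tert-butyl[4-({(3S)-5-[(1R,3R)-1,3-dimethyl-2-methylidenecyclohexyl]-3-methylpent-1-en-3-yl}oxy)-3-methoxy-5-vinylphenoxy]dimethylsilane
Conditions: Pd2(dba)3·CHCl3 (2 mol %), (1S,2S)-N,N'-bis[2-(diphenylphosphino)benzoyl]cyclohexane-1,2-diamine (6 mol %), n-Bu4NCl (30 mol %), CH2Cl2, rt
Reagents that add atoms: none
Why: Zerovalent palladium ionises carbonate 16 with loss of CO2 and methoxide, which deprotonates phenol 21, and the resulting π-allyl complex carries the tether syn and the methyl anti as dictated by the E alkene. The phenoxide then attacks the more substituted allyl terminus on the face opposite the metal and forms the O1–C2 bond; this is an asymmetric Tsuji–Trost allylic etherification of the kind known for phenols with geranyl-type carbonates, here with a doubly ortho-substituted phenol at the edge of that scope. No ring is closed in this operation, the pyran ring being left for the metathesis of step 13. The new stereocentre (the future C2, S) is controlled by the ligand enantiomer acting on the geometrically defined allyl unit, so the Z carbonate or the antipodal ligand would deliver the epimer. Two selectivities are needed, branched over linear attack and one allyl enantioface: the first is secured by this ligand class, which steers oxygen nucleophiles to the terminus that best carries positive charge, and the second by the single E geometry from step 7 together with chloride-accelerated π–σ–π equilibration through the CH2 terminus, which lets the chiral pocket and not the ionisation event decide. The exocyclic methylene and the styrene of 21 cannot be ionised and should stay untouched.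

Step 13
Reactants: 22 tert-butyl[4-({(3S)-5-[(1R,3R)-1,3-dimethyl-2-methylidenecyclohexyl]-3-methylpent-1-en-3-yl}oxy)-3-methoxy-5-vinylphenoxy]dimethylsilane
Product: 23 tert-butyl({(2S)-2-{2-[(1R,3R)-1,3-dimethyl-2-methylidenecyclohexyl]ethyl}-8-methoxy-2-methyl-2H-chromen-6-yl}oxy)dimethylsilane
Conditions: second-generation Grubbs catalyst RuCl2(=CHPh)(H2IMes)(PCy3) (5 mol %), CH2Cl2 (0.005 M), 40 °C
Reagents that add atoms: none
Why: Ring-closing metathesis between the aryl vinyl group and the vinyl group on C2 forms C3=C4 and the six-membered pyran with loss of ethene; the 1,1-disubstituted exocyclic methylene, flanked by a quaternary and a tertiary carbon, is too hindered to enter the cycle, and C2 is not involved.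

Step 14
Reactants: 23 tert-butyl({(2S)-2-{2-[(1R,3R)-1,3-dimethyl-2-methylidenecyclohexyl]ethyl}-8-methoxy-2-methyl-2H-chromen-6-yl}oxy)dimethylsilane
Product: 24 (2S)-2-{2-[(1R,3R)-1,3-dimethyl-2-methylidenecyclohexyl]ethyl}-8-methoxy-2-methyl-2H-chromen-6-ol
Conditions: TBAF (1.1 equiv), AcOH (1.1 equiv), THF, 0 °C, argon
Reagents that add atoms: none
Why: Fluoride-driven cleavage of the aryl silyl ether, buffered with acetic acid so that the electron-rich phenol is not exposed to air as its phenoxide.

Step 15
Reactants: 24 (2S)-2-{2-[(1R,3R)-1,3-dimethyl-2-methylidenecyclohexyl]ethyl}-8-methoxy-2-methyl-2H-chromen-6-ol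
Product: 25 (2S)-2-{2-[(1R,3R)-1,3-dimethyl-2-methylidenecyclohexyl]ethyl}-8-methoxy-2-methyl-2H-chromene-5,6-dione
Conditions: IBX (1.1 equiv), DMF, rt, dark, argon
Reagents that add atoms: 2-iodoxybenzoic acid (O=C1OI(=O)(O)c2ccccc12)
Why: IBX ortho-oxygenation of a phenol: the phenol binds pentavalent iodine, oxygen is delivered intramolecularly to an ortho carbon, and the trivalent iodine catechol intermediate collapses to the ortho-quinone; C5 is expected to be preferred because it is para to the C8 methoxy group whereas C7 is crowded by that group, and the 5,6-dione is a doubly vinylogous ester.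

Step 16
Reactants: 25 (2S)-2-{2-[(1R,3R)-1,3-dimethyl-2-methylidenecyclohexyl]ethyl}-8-methoxy-2-methyl-2H-chromene-5,6-dione
Product: 26 (2S)-2-{2-[(1R,3R)-1,3-dimethyl-2-methylidenecyclohexyl]ethyl}-8-methoxy-2-methyl-2H-chromene-5,6-diol (CNP0329505.1)
Conditions: Na2S2O4 (excess), THF/H2O, 0 °C, argon; crude 25 used at once
Reagents that add atoms: none
Why: Two-electron dithionite reduction of the ortho-quinone to the catechol under cold, oxygen-free conditions, which leaves both alkenes and all stereocentres untouched.

**Compound list**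

1 | 2,6-dimethylcyclohexanone (cis/trans mixture) | CC1CCCC(C)C1=O | starting material
2 | (S)-1-phenylethylamine | C[C@H](N)c1ccccc1 | starting material
3 | (S)-N-(2,6-dimethylcyclohexylidene)-1-phenylethanamine | CC1CCCC(C)C1=N[C@@H](C)c1ccccc1 | intermediate
4 | methyl vinyl ketone | C=CC(C)=O | starting material
5 | 4-[(1R)-1,3-dimethyl-2-{[(1S)-1-phenylethyl]imino}cyclohexyl]butan-2-one (Michael adduct imine, not isolated) | C[C@H](N=C1C(C)CCC[C@]1(C)CCC(C)=O)c1ccccc1 | intermediate
6 | (2R)-2,6-dimethyl-2-(3-oxobutyl)cyclohexan-1-one (C6 epimers) | O=C1C(C)CCC[C@]1(C)CCC(C)=O | intermediate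
7 | (4aR)-8a-hydroxy-4a,8-dimethyloctahydronaphthalen-2(1H)-one (ketol, not isolated) | O=C1CC2(O)C(C)CCC[C@]2(C)CC1 | intermediate
8 | (4aR,8R)-4a,8-dimethyl-4,4a,5,6,7,8-hexahydronaphthalen-2(3H)-one | O=C1C=C2[C@H](C)CCC[C@]2(C)CC1 | intermediate
9 | (4aR,8R)-1,8a-epoxy-4a,8-dimethyloctahydronaphthalen-2(1H)-one (both oxirane epimers) | O=C1C2OC23[C@H](C)CCC[C@]3(C)CC1 | intermediate
10 | tosylhydrazone of 9 (not isolated) | Cc1ccc(cc1)S(=O)(=O)NN=C1C2OC23[C@H](C)CCC[C@]3(C)CC1 | intermediate
11 | (2R,6R)-2-(but-3-yn-1-yl)-2,6-dimethylcyclohexan-1-one | O=C1[C@H](C)CCC[C@]1(C)CCC#C | intermediate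
12 | (1R,3R)-1-(but-3-yn-1-yl)-1,3-dimethyl-2-methylidenecyclohexane | C=C1[C@H](C)CCC[C@]1(C)CCC#C | intermediate
13 | [(1E)-4-[(1R,3R)-1,3-dimethyl-2-methylidenecyclohexyl]-2-methylbut-1-en-1-yl]dimethylalane (not isolated) | C=C1[C@H](C)CCC[C@]1(C)CC/C(C)=C/[Al](C)C | intermediate
14 | lithium butyl[(1E)-4-[(1R,3R)-1,3-dimethyl-2-methylidenecyclohexyl]-2-methylbut-1-en-1-yl]dimethylalanate (not isolated) | C=C1[C@H](C)CCC[C@]1(C)CC/C(C)=C/[Al-](C)(C)CCCC.[Li+] | intermediate
15 | (2E)-5-[(1R,3R)-1,3-dimethyl-2-methylidenecyclohexyl]-3-methylpent-2-en-1-ol | C=C1[C@H](C)CCC[C@]1(C)CC/C(C)=C/CO | intermediate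
16 | (2E)-5-[(1R,3R)-1,3-dimethyl-2-methylidenecyclohexyl]-3-methylpent-2-en-1-yl methyl carbonate | C=C1[C@H](C)CCC[C@]1(C)CC/C(C)=C/COC(=O)OC | intermediate
17 | 5-bromovanillin | COc1cc(C=O)cc(Br)c1O | starting material
18 | 4-hydroxy-3-methoxy-5-vinylbenzaldehyde | COc1cc(C=O)cc(C=C)c1O | intermediate
19 | 4-hydroxy-3-methoxy-5-vinylphenyl formate (not isolated) | COc1cc(OC=O)cc(C=C)c1O | intermediate
20 | 2-methoxy-6-vinylbenzene-1,4-diol | COc1cc(O)cc(C=C)c1O | intermediate
21 | 4-(tert-butyldimethylsilyloxy)-2-methoxy-6-vinylphenol | C=Cc1cc(O[Si](C)(C)C(C)(C)C)cc(OC)c1O | intermediate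
22 | tert-butyl[4-({(3S)-5-[(1R,3R)-1,3-dimethyl-2-methylidenecyclohexyl]-3-methylpent-1-en-3-yl}oxy)-3-methoxy-5-vinylphenoxy]dimethylsilane | C=C1[C@H](C)CCC[C@]1(C)CC[C@@](Oc1c(OC)cc(O[Si](C)(C)C(C)(C)C)cc1C=C)(C)C=C | intermediate
23 | tert-butyl({(2S)-2-{2-[(1R,3R)-1,3-dimethyl-2-methylidenecyclohexyl]ethyl}-8-methoxy-2-methyl-2H-chromen-6-yl}oxy)dimethylsilane | C=C1[C@H](C)CCC[C@]1(C)CC[C@@]1(C)C=Cc2cc(O[Si](C)(C)C(C)(C)C)cc(OC)c2O1 | intermediate
24 | (2S)-2-{2-[(1R,3R)-1,3-dimethyl-2-methylidenecyclohexyl]ethyl}-8-methoxy-2-methyl-2H-chromen-6-ol | C=C1[C@H](C)CCC[C@]1(C)CC[C@@]1(C)C=Cc2cc(O)cc(OC)c2O1 | intermediate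
25 | (2S)-2-{2-[(1R,3R)-1,3-dimethyl-2-methylidenecyclohexyl]ethyl}-8-methoxy-2-methyl-2H-chromene-5,6-dione | C=C1[C@H](C)CCC[C@]1(C)CC[C@@]1(C)C=CC2=C(O1)C(OC)=CC(=O)C2=O | intermediate
26 | (2S)-2-{2-[(1R,3R)-1,3-dimethyl-2-methylidenecyclohexyl]ethyl}-8-methoxy-2-methyl-2H-chromene-5,6-diol (CNP0329505.1) | C=C1[C@H](C)CCC[C@]1(C)CC[C@@]1(C)C=Cc2c(O)c(O)cc(OC)c2O1 | target

**Step count**

Total: 16 steps. Longest linear sequence: 13 steps (steps 1–8, then 12–16); the arene branch is steps 9–11.

**Steps most likely to fail**

Step 12. The doubly ortho-substituted phenoxide may attack the allyl complex slowly. Attack at the primary terminus, elimination of the allyl unit to a diene, or erosion of the enantioselectivity could then compete. The fallback sets out from allylic alcohol 15 and comes back to the route at chromene 23, replacing steps 8–13 and vinylphenol 21. Oxidation of 15 with MnO2 in CH2Cl2 should give (2E)-5-[(1R,3R)-1,3-dimethyl-2-methylidenecyclohexyl]-3-methylpent-2-enal F1. Commercial 2-methoxybenzene-1,4-diol, silylated at its unhindered hydroxyl (TBSCl, imidazole), should give 4-(tert-butyldimethylsilyloxy)-2-methoxyphenol F2. Heating F1 and F2 with PhB(OH)2 and a little propionic acid in toluene with removal of water should give the 4-alkenyl-2-phenyl-4H-1,3,2-benzodioxaborin F3. This should lose phenylboronic acid to the ortho-quinone methide F4, which closes to 23 by oxa-6π electrocyclisation. In this fallback C2 forms without control, so both C2 epimers are expected and would have to be separated by preparative chromatography on a chiral stationary phase before step 14.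

Step 15. Both ortho positions of the C6 phenol are flanked by a substituent, so oxygen delivery to C7 may compete with delivery to C5 and give the isomeric quinone. The fallback sets out from carbonate 16 and comes back at quinone 25, using an isomeric arene whose phenol has only one free ortho position. Baeyer–Villiger oxidation of commercial 2-bromo-3-hydroxy-4-methoxybenzaldehyde (mCPBA, CH2Cl2) should give 2-bromo-3-hydroxy-4-methoxyphenyl formate F5. Methanolysis (K2CO3, MeOH) should give 2-bromo-4-methoxybenzene-1,3-diol F6. Suzuki–Miyaura vinylation (potassium vinyltrifluoroborate, Pd(OAc)2, SPhos, K3PO4, dioxane/H2O) should give 4-methoxy-2-vinylbenzene-1,3-diol F7. Silylation of the hydroxyl remote from the methoxy group should give 3-(tert-butyldimethylsilyloxy)-6-methoxy-2-vinylphenol F8. Etherification of F8 with 16 under the conditions of step 12 should give tert-butyl[2-({(3S)-5-[(1R,3R)-1,3-dimethyl-2-methylidenecyclohexyl]-3-methylpent-1-en-3-yl}oxy)-3-methoxy-6-vinylphenoxy... in its 3-silyloxy-6-methoxy-2-vinylphenyl form, the tertiary ether F9. Metathesis as in step 13 should give the 5-silyloxy-8-methoxy-2H-chromene F10, and buffered fluoride should give (2S)-2-{2-[(1R,3R)-1,3-dimethyl-2-methylidenecyclohexyl]ethyl}-8-methoxy-2-methyl-2H-chromen-5-ol F11. The only free ortho position of F11 is C6, so IBX can lead only to 25.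

Step 6. The carbonyl lies between a quaternary and a tertiary carbon, so methylenation may stall, and forcing or basic conditions would epimerise C6. The fallback sets out from ketone 11 and comes back at 12 by a Peterson olefination. Addition of Me3SiCH2Li pre-mixed with CeCl3 (excess, THF, −78 °C) should give (2R,6R)-2-(but-3-yn-1-yl)-2,6-dimethyl-1-[(trimethylsilyl)methyl]cyclohexan-1-ol F12; the low basicity of the organocerium species should spare C6, and the alkyne proton is restored on quench. Elimination with KH in THF should then give 12.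

**Further compounds**

F1 | step 12 | (2E)-5-[(1R,3R)-1,3-dimethyl-2-methylidenecyclohexyl]-3-methylpent-2-enal | C=C1[C@H](C)CCC[C@]1(C)CC/C(C)=C/C=O
F2 | step 12 | 4-(tert-butyldimethylsilyloxy)-2-methoxyphenol | COc1cc(O[Si](C)(C)C(C)(C)C)ccc1O
F3 | step 12 | 6-(tert-butyldimethylsilyloxy)-4-{(1E)-4-[(1R,3R)-1,3-dimethyl-2-methylidenecyclohexyl]-2-methylbut-1-en-1-yl}-8-methoxy-2-phenyl-4H-1,3,2-benzodioxaborin | C=C1[C@H](C)CCC[C@]1(C)CC/C(C)=C/C1OB(c2ccccc2)Oc2c(OC)cc(O[Si](C)(C)C(C)(C)C)cc21
F4 | step 12 | 4-(tert-butyldimethylsilyloxy)-6-{(2E)-5-[(1R,3R)-1,3-dimethyl-2-methylidenecyclohexyl]-3-methylpent-2-en-1-ylidene}-2-methoxycyclohexa-2,4-dien-1-one | C=C1[C@H](C)CCC[C@]1(C)CC/C(C)=C/C=C1C=C(O[Si](C)(C)C(C)(C)C)C=C(OC)C1=O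
F5 | step 15 | 2-bromo-3-hydroxy-4-methoxyphenyl formate | COc1ccc(OC=O)c(Br)c1O
F6 | step 15 | 2-bromo-4-methoxybenzene-1,3-diol | COc1ccc(O)c(Br)c1O
F7 | step 15 | 4-methoxy-2-vinylbenzene-1,3-diol | COc1ccc(O)c(C=C)c1O
F8 | step 15 | 3-(tert-butyldimethylsilyloxy)-6-methoxy-2-vinylphenol | COc1ccc(O[Si](C)(C)C(C)(C)C)c(C=C)c1O
F9 | step 15 | tert-butyl[2-({(3S)-5-[(1R,3R)-1,3-dimethyl-2-methylidenecyclohexyl]-3-methylpent-1-en-3-yl}oxy)-... 3-silyloxy-6-methoxy-2-vinylphenyl tertiary ether | C=C1[C@H](C)CCC[C@]1(C)CC[C@@](Oc1c(OC)ccc(O[Si](C)(C)C(C)(C)C)c1C=C)(C)C=C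
F10 | step 15 | tert-butyl({(2S)-2-{2-[(1R,3R)-1,3-dimethyl-2-methylidenecyclohexyl]ethyl}-8-methoxy-2-methyl-2H-chromen-5-yl}oxy)dimethylsilane | C=C1[C@H](C)CCC[C@]1(C)CC[C@@]1(C)C=Cc2c(O[Si](C)(C)C(C)(C)C)ccc(OC)c2O1
F11 | step 15 | (2S)-2-{2-[(1R,3R)-1,3-dimethyl-2-methylidenecyclohexyl]ethyl}-8-methoxy-2-methyl-2H-chromen-5-ol | C=C1[C@H](C)CCC[C@]1(C)CC[C@@]1(C)C=Cc2c(O)ccc(OC)c2O1
F12 | step 6 | (2R,6R)-2-(but-3-yn-1-yl)-2,6-dimethyl-1-[(trimethylsilyl)methyl]cyclohexan-1-ol | C[Si](C)(C)CC1(O)[C@H](C)CCC[C@]1(C)CCC#C
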